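The summer run, charged with twice the substrate of the noon run, holds less ring than the noon run: on average 61.1 % against 74.8 %. The flask asked about is the noon run carried on to 2.5 h.

| flask | substrate | remark | time |
|---|---|---|---|
| noon | 0.20 M | the very flask that is asked about, followed so far |  |
| summer | 0.40 M | run made earlier |  |
| flask | 0.20 M |  | 2.5 h |

noon run (percent of the substrate charged)

| time / min | substrate / % | ring / % | open dimer / % |
|---|---|---|---|
| 2.50 | 0 | 74.1 | 24.8 |
| 6.00 | 0.3 | 74.0 | 25.8 |
| 12.0 | 0 | 74.2 | 24.3 |
| 20.0 | 0 | 75.5 | 25.2 |
| 25.0 | 0.8 | 75.8 | 26.6 |
| 40.0 | 0.5 | 74.9 | 25.3 |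
| 50.0 | 0.6 | 75.0 | 25.4 |

summer run (percent of the substrate charged)

| time / h | substrate / % | ring / % | open dimer / % |
|---|---|---|---|
| 0.133 | 0.7 | 60.7 | 39.6 |
| 0.417 | 0 | 61.7 | 38.6 |
| 0.667 | 0 | 61.2 | 38.2 |
| 1.00 | 0 | 60.8 | 39.6 |
| 1.50 | 0 | 61.0 | 38.8 |
| 2.00 | 0.8 | 60.8 | 38.4 |
| 2.50 | 0.5 | 61.2 | 40.0 |

(each reading ± 0.5 percentage points)

- percentages count the substrate that a species holds: one open dimer counts as two
- steps under discussion: 2 substrate -> open dimer; substrate -> ring
- the reaction counts as stopped when no species that holds the substrate changes by six tenths of a point or more over the second half of the time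

- the state of affairs at 2.5 h: stopped, and by what, or still going (forward and back rates have come level / all of the substrate has reacted / it is still moving)
- part of the substrate gone at 2.5 h
- the ring standing at 2.5 h, as a percentage of the substrate charged
- the open dimer standing at 2.5 h, as a percentage of the substrate charged

What would have to be true for this flask to stop some other way? If forward and back rates came level, c(open dimer) over c(ring) squared would match in both runs. But the summer value over the noon value reads 1.16, not one. If the flask were still moving, the readings would drift. But the summer ring reads 60.8 % at 1.00 h and 61.2 % at 2.50 h.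

So I take kinetic control, not thermodynamic. The ring step goes with c(substrate), the open-dimer step with c(substrate) squared. Let c* be the c(substrate) at which both steps use substrate equally fast. Integrating the ring rate over the substrate lost, from the charge c to nothing, gives a ring share of (c*/c) ln(1 + c/c*). Set against the summer mean, that gives the crossover concentration c* as 0.267 M, so the summer charge stands at 1.50 times c*. For this flask I reckon 74.6 % ring. The noon readings, which did not enter c*, average 74.8 % ring.

The forecast says all of the substrate has reacted, with 100 % gone, 74.9 % ring and 25.1 % open dimer, and concludes that “the reaction stops by exhausting the substrate”. Its ring is higher than mine by 0.30 percentage points.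

The flask gives all of the substrate has reacted, with 100 % gone, 74.6 % ring and 25.4 % open dimer.

    2 substrate → open dimer (k = 0.120 L mol⁻¹ s⁻¹)
    substrate → ring (k = 0.0640 s⁻¹)

At the start of this flask the ring step uses substrate 1.3 times as fast as the open-dimer step, and c* over the charge gives 1.33. At 0.00245 h that ratio stands at 3.1. The neighbour flask is charged with 0.80 M of substrate, more than c*; the same integral gives it 46.2 % ring, and it holds 46.2 %.

(Readings and results stem from a simulated flask from invented constants; noise was put on by code.)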